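**Retrosynthetic overview**

1. The target is an ent-labdane: trans-fused rings A and B with a dienyl carbinol chain on C9. The plan rests on the O–C6–C7=C8–C17–O array of ring B (axial α acetate on C6, C7=C8 alkene, acetoxymethyl C17), which is the 1,4-adduct of a semicyclic C6=C7–C8=C17 diene.
2. Key disconnection: the C17–O and C6–O bonds and the C7=C8 alkene come from an 11-silyloxy-ent-drima-6,8(17)-diene by palladium-catalysed 1,4-diacetoxylation.
3. The diene comes from a C8 ketone (C6=C7 by Saegusa–Ito, C8=C17 by Wittig). The ketone comes from the bicyclic β-keto ester, in which ring A and then ring B close in one cationic bicyclisation of the geranyl acetoacetate; the racemate is resolved as its (2R,3R)-butanediol ketals.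
4. Side chain: the E C11=C12 alkene is made by Julia–Kocienski olefination of the core C11 tetrazolyl sulfone with (S)-2-methyl-2-(triethylsilyloxy)but-3-enal, made from (R)-2-methylglycidol (source of C13). The core C11 aldehyde is avoided because its C9–H is allylic and α to the carbonyl, so enolisation could expel the C6 acetate.
5. Last step: removal of the silyl group from O13.

Key step: step 8

Remark: labdane numbering is used for the core (C17 on C8, C20 = methyl on C10). α and β name the real faces of the enantiomer drawn: the C10 methyl, the C9 substituent and the C6 acetate are α; H5 and H9 are β.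
Assumption: the two diastereomeric ketals of step 3 are separable on silica or by crystallisation, and the ent-series diastereomer is identified by X-ray analysis or by the sign of rotation of the ketone regenerated from a sample.
The tert-butyldimethylsilyl group is replaced by tert-butyldiphenylsilyl (TBDPS) on O11, because the ether must survive acetic acid in step 8.

**Route**

Step 1
Reactants: 1 methyl acetoacetate; 2 geranyl chloride
Product: 3 methyl (6E)-7,11-dimethyl-3-oxododeca-6,10-dienoate
Conditions: NaH, THF, 0 °C; n-BuLi, 0 °C; then 2, 0 °C → rt; dilute HCl work-up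
Reagents that add atoms: none
Why: Acetoacetate dianion γ-alkylation: the more basic terminal carbanion displaces the primary allylic chloride by SN2 and the E-alkene is untouched.

Step 2
Reactants: 3 methyl (6E)-7,11-dimethyl-3-oxododeca-6,10-dienoate
Product: 4 racemic methyl (1S*,4aR*,8aR*)-5,5,8a-trimethyl-2-oxodecahydronaphthalene-1-carboxylate (trans-fused; ester equatorial)
Conditions: SnCl4, CH2Cl2, 0 °C → rt
Reagents that add atoms: none
Why: Proton-initiated cationic polyene bicyclisation terminated by C-alkylation of the β-keto ester enol (ring A, then ring B, chair–chair transition state), so the E-alkene fixes the trans ring fusion and the enolisable C9 ester settles equatorial; the product is racemic.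

Step 3
Reactants: 4 racemic bicyclic keto ester
Product: 5 (4R,5R)-4,5-dimethyl-1,3-dioxolane ketal (at C8) of methyl (1S,4aR,8aR)-5,5,8a-trimethyl-2-oxodecahydronaphthalene-1-carboxylate
Conditions: (2R,3R)-butane-2,3-diol, TsOH·H2O (cat.), benzene, reflux, Dean–Stark; separation of the two diastereomers by chromatography or crystallisation
Reagents that add atoms: (2R,3R)-butane-2,3-diol, C[C@@H](O)[C@@H](C)O
Why: Acid-catalysed ketalisation; the diol is C2-symmetric, so no stereocentre arises at C8, the racemate gives exactly two diastereomers, and their separation is a classical covalent resolution in which the auxiliary also protects the ketone.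

Step 4
Reactants: 5 chiral ketal ester
Product: 7 (1R,4aR,8aR)-1-(hydroxymethyl)-5,5,8a-trimethyloctahydronaphthalen-2(1H)-one, via ketal alcohol 6 (not isolated)
Conditions: LiAlH4, THF, 0 °C → rt; then 2 M HCl, THF, 40 °C
Reagents that add atoms: water, O
Why: LiAlH4 reduces the ester to the primary alcohol while the ketone is masked, and aqueous acid then hydrolyses the dioxolane; C9 keeps its equatorial substituent, the stable epimer of the β-hydroxy ketone.

Step 5
Reactants: 7 hydroxy ketone
Product: 8 (1R,4aR,8aR)-1-[(tert-butyldiphenylsilyloxy)methyl]-5,5,8a-trimethyloctahydronaphthalen-2(1H)-one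
Conditions: TBDPSCl, imidazole, DMF, rt
Reagents that add atoms: tert-butyl(chloro)diphenylsilane, CC(C)(C)[Si](Cl)(c1ccccc1)c1ccccc1
Why: Standard silylation of the primary alcohol; the TBDPS ether is chosen because it must later withstand acetic acid.

Step 6
Reactants: 8 silyloxy ketone
Product: 10 (1R,4aR,8aR)-1-[(tert-butyldiphenylsilyloxy)methyl]-5,5,8a-trimethyl-4a,5,6,7,8,8a-hexahydronaphthalen-2(1H)-one, via trimethylsilyl enol ether 9 (not isolated)
Conditions: LiN(iPr)2, Me3SiCl, THF, −78 °C; then Pd(OAc)2 (1.1 equiv), MeCN, rt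
Reagents that add atoms: none
Why: Saegusa–Ito dehydrogenation: kinetic deprotonation takes the unhindered C7 methylene (C9 is tertiary and next to the quaternary C10), and the palladium enolate formed from the silyl enol ether loses hydride from C6 to give the C6=C7 enone.

Step 7
Reactants: 10 the 6-en-8-one
Product: 11 11-(tert-butyldiphenylsilyloxy)-ent-drima-6,8(17)-diene
Conditions: Ph3PCH3Br, KOtBu, THF, 0 °C → rt
Reagents that add atoms: methyltriphenylphosphonium bromide, C[P+](c1ccccc1)(c1ccccc1)c1ccccc1.[Br-]
Why: Wittig methylenation of the C8 carbonyl (1,2-addition of the ylide to the enone), as used for the saturated C8 ketone of this ring system; no stereocentre is formed.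

Step 8
Reactants: 11 11-(tert-butyldiphenylsilyloxy)-ent-drima-6,8(17)-diene
Product: 12 6α,17-diacetoxy-11-(tert-butyldiphenylsilyloxy)-ent-drim-7-ene
Conditions: Pd(OAc)2 (5 mol%), LiCl (20 mol%), LiOAc·2H2O, 1,4-benzoquinone (2 equiv), AcOH, rt
Reagents that add atoms: acetic acid, CC(=O)O; lithium acetate, CC(=O)[O-].[Li+]
Why: Divalent palladium binds the s-trans C6=C7–C8=C17 diene on the β face, away from the axial methyls on C4 and C10, and acetate adds to the exocyclic terminus C17 to give a π-allyl complex over C8–C7–C6 with the metal still on the β face. Chloride on palladium suppresses migration of metal-bound acetate, so the second acetate attacks from outside, anti to the metal, and the quinone-bound complex releases zerovalent palladium, which benzoquinone returns to divalent palladium. The closest known reaction type is the palladium-catalysed, benzoquinone-mediated 1,4-diacetoxylation of conjugated dienes under chloride control. No ring is closed. The new stereocentre C6 is controlled by the face of the metal: anti attack on the β-bound allyl puts the oxygen on the α face, axial and syn to the C10 methyl. The step needs attack at C6 and not at C8 and β-face complexation; the fully substituted C8 terminus (1,4-addition also leaves the more substituted C7=C8 alkene) and the two axial methyls on the α face should secure both.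

Step 9
Reactants: 12 silyl ether diacetate
Product: 13 6α,17-diacetoxy-ent-drim-7-en-11-ol
Conditions: HF·pyridine, pyridine, THF, 0 °C → rt
Reagents that add atoms: none
Why: Fluoride cleavage of the Si–O bond under buffered, non-basic conditions, which leave both acetates in place and give no chance for acetyl migration from O17 to O11.

Step 10
Reactants: 13 C11 alcohol
Product: 14 6α,17-diacetoxy-11-[(1-phenyl-1H-tetrazol-5-yl)sulfanyl]-ent-drim-7-ene
Conditions: 1-phenyl-1H-tetrazole-5-thiol, PPh3, DIAD, THF, 0 °C → rt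
Reagents that add atoms: 1-phenyl-1H-tetrazole-5-thiol, Sc1nnnn1-c1ccccc1
Why: Mitsunobu thioetherification: the acidic tetrazolethiol displaces the primary C11 alkoxyphosphonium ion by SN2; no stereocentre is touched.

Step 11
Reactants: 14 sulfide
Product: 15 6α,17-diacetoxy-11-[(1-phenyl-1H-tetrazol-5-yl)sulfonyl]-ent-drim-7-ene
Conditions: (NH4)6Mo7O24·4H2O (cat.), 30% H2O2, EtOH, 0 °C → rt
Reagents that add atoms: hydrogen peroxide, OO
Why: Molybdate-catalysed peroxide oxidation of the sulfide to the sulfone; the C7=C8 alkene is deactivated by its two allylic acetates and should not be epoxidised.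

Step 12
Reactants: 16 (R)-2-methylglycidol
Product: 17 (S)-2-[(4-methoxybenzyloxy)methyl]-2-methyloxirane
Conditions: NaH, 4-methoxybenzyl chloride, Bu4NI (cat.), THF/DMF, 0 °C → rt
Reagents that add atoms: 4-methoxybenzyl chloride, COc1ccc(CCl)cc1
Why: Williamson etherification of the primary alkoxide; the quaternary stereocentre is not involved (the descriptor changes from R to S only through the priority rules).

Step 13
Reactants: 17 protected glycidol
Product: 18 (S)-1-(4-methoxybenzyloxy)-2-methylbut-3-en-2-ol
Conditions: Me3S+ I−, n-BuLi, THF, −10 °C → rt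
Reagents that add atoms: trimethylsulfonium iodide, C[S+](C)C.[I-]
Why: Epoxide-to-allylic-alcohol homologation: dimethylsulfonium methylide opens the epoxide at its CH2 and excess ylide converts the β-alkoxy sulfonium salt into the vinyl group, so no bond to the stereocentre is broken.

Step 14
Reactants: 18 tertiary allylic alcohol
Product: 19 (S)-1-(4-methoxybenzyloxy)-2-methyl-2-(triethylsilyloxy)but-3-ene
Conditions: Et3SiOTf, 2,6-lutidine, CH2Cl2, −78 → 0 °C
Reagents that add atoms: triethylsilyl trifluoromethanesulfonate, CC[Si](CC)(CC)OS(=O)(=O)C(F)(F)F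
Why: A silyl triflate with a hindered pyridine base silylates the tertiary allylic alcohol without ionising it.

Step 15
Reactants: 19 bis-ether
Product: 20 (S)-2-methyl-2-(triethylsilyloxy)but-3-en-1-ol
Conditions: DDQ, CH2Cl2/pH 7 buffer, 0 °C → rt
Reagents that add atoms: none
Why: Oxidative removal of the 4-methoxybenzyl ether by hydride abstraction and hydrolysis of the oxocarbenium ion; the silyl ether and the vinyl group are inert.

Step 16
Reactants: 20 primary alcohol
Product: 21 (S)-2-methyl-2-(triethylsilyloxy)but-3-enal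
Conditions: Dess–Martin periodinane, NaHCO3, CH2Cl2, 0 °C → rt
Reagents that add atoms: none
Why: Dess–Martin oxidation under buffered conditions gives an aldehyde without α-hydrogen, which can neither epimerise nor move into conjugation.

Step 17
Reactants: 15 core C11 sulfone; 21 (S)-2-methyl-2-(triethylsilyloxy)but-3-enal
Product: 22 (13S)-6α,17-diacetoxy-13-(triethylsilyloxy)-ent-labda-7,11E,14-triene
Conditions: KN(SiMe3)2 added to 15 and 21 (2 equiv), DME, −60 °C → rt
Reagents that add atoms: none
Why: Julia–Kocienski olefination under Barbier conditions: the C11 sulfonyl carbanion adds to the non-enolisable aldehyde, and Smiles rearrangement followed by anti elimination of SO2 and the tetrazolone should give the E C11=C12 alkene, favoured by the potassium counter-ion in DME and the bulk at C9 and C13; C13 is carried unchanged from the aldehyde.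

Step 18
Reactants: 22 silyl-protected target
Product: 23 (13S)-6α,17-diacetoxy-ent-labda-7,11E,14-trien-13-ol (CNP0103498.1)
Conditions: HF·pyridine, pyridine, THF, 0 °C → rt
Reagents that add atoms: none
Why: Buffered fluoride removes the triethylsilyl group without acid strong enough to ionise the doubly allylic tertiary alcohol and without base that would cleave the acetates.

**Compound list**

1 | methyl acetoacetate | COC(=O)CC(C)=O | starting material
2 | geranyl chloride | CC(C)=CCC/C(C)=C/CCl | starting material
3 | methyl (6E)-7,11-dimethyl-3-oxododeca-6,10-dienoate | CC(C)=CCC/C(C)=C/CCC(=O)CC(=O)OC | intermediate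
4 | racemic methyl (1S*,4aR*,8aR*)-5,5,8a-trimethyl-2-oxodecahydronaphthalene-1-carboxylate (SMILES shows the enantiomer carried on) | COC(=O)[C@@H]1C(=O)CC[C@@H]2C(C)(C)CCC[C@@]12C | intermediate
5 | (4R,5R)-4,5-dimethyl-1,3-dioxolane ketal of methyl (1S,4aR,8aR)-5,5,8a-trimethyl-2-oxodecahydronaphthalene-1-carboxylate | COC(=O)[C@@H]1C3(O[C@H](C)[C@@H](C)O3)CC[C@@H]2C(C)(C)CCC[C@@]12C | intermediate
6 | (4R,5R)-4,5-dimethyl-1,3-dioxolane ketal of (1R,4aR,8aR)-1-(hydroxymethyl)-5,5,8a-trimethyloctahydronaphthalen-2(1H)-one | OC[C@@H]1C3(O[C@H](C)[C@@H](C)O3)CC[C@@H]2C(C)(C)CCC[C@@]12C | intermediate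
7 | (1R,4aR,8aR)-1-(hydroxymethyl)-5,5,8a-trimethyloctahydronaphthalen-2(1H)-one | OC[C@@H]1C(=O)CC[C@@H]2C(C)(C)CCC[C@@]12C | intermediate
8 | (1R,4aR,8aR)-1-[(tert-butyldiphenylsilyloxy)methyl]-5,5,8a-trimethyloctahydronaphthalen-2(1H)-one | CC(C)(C)[Si](OC[C@@H]1C(=O)CC[C@@H]2C(C)(C)CCC[C@@]12C)(c1ccccc1)c1ccccc1 | intermediate
9 | trimethylsilyl enol ether of 8 (C7=C8, O-silylated at C8) | CC(C)(C)[Si](OC[C@@H]1C(O[Si](C)(C)C)=CC[C@@H]2C(C)(C)CCC[C@@]12C)(c1ccccc1)c1ccccc1 | intermediate
10 | (1R,4aR,8aR)-1-[(tert-butyldiphenylsilyloxy)methyl]-5,5,8a-trimethyl-4a,5,6,7,8,8a-hexahydronaphthalen-2(1H)-one (the 6-en-8-one) | CC(C)(C)[Si](OC[C@@H]1C(=O)C=C[C@@H]2C(C)(C)CCC[C@@]12C)(c1ccccc1)c1ccccc1 | intermediate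
11 | 11-(tert-butyldiphenylsilyloxy)-ent-drima-6,8(17)-diene | CC(C)(C)[Si](OC[C@@H]1C(=C)C=C[C@@H]2C(C)(C)CCC[C@@]12C)(c1ccccc1)c1ccccc1 | intermediate
12 | 6α,17-diacetoxy-11-(tert-butyldiphenylsilyloxy)-ent-drim-7-ene | CC(C)(C)[Si](OC[C@@H]1C(COC(C)=O)=C[C@H](OC(C)=O)[C@@H]2C(C)(C)CCC[C@@]12C)(c1ccccc1)c1ccccc1 | intermediate
13 | 6α,17-diacetoxy-ent-drim-7-en-11-ol | OC[C@@H]1C(COC(C)=O)=C[C@H](OC(C)=O)[C@@H]2C(C)(C)CCC[C@@]12C | intermediate
14 | 6α,17-diacetoxy-11-[(1-phenyl-1H-tetrazol-5-yl)sulfanyl]-ent-drim-7-ene | c1ccccc1-n1nnnc1SC[C@@H]1C(COC(C)=O)=C[C@H](OC(C)=O)[C@@H]2C(C)(C)CCC[C@@]12C | intermediate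
15 | 6α,17-diacetoxy-11-[(1-phenyl-1H-tetrazol-5-yl)sulfonyl]-ent-drim-7-ene | c1ccccc1-n1nnnc1S(=O)(=O)C[C@@H]1C(COC(C)=O)=C[C@H](OC(C)=O)[C@@H]2C(C)(C)CCC[C@@]12C | intermediate
16 | (R)-2-methylglycidol, (R)-(2-methyloxiran-2-yl)methanol | C[C@]1(CO1)CO | starting material
17 | (S)-2-[(4-methoxybenzyloxy)methyl]-2-methyloxirane | C[C@]1(CO1)COCc1ccc(OC)cc1 | intermediate
18 | (S)-1-(4-methoxybenzyloxy)-2-methylbut-3-en-2-ol | C=C[C@](C)(O)COCc1ccc(OC)cc1 | intermediate
19 | (S)-1-(4-methoxybenzyloxy)-2-methyl-2-(triethylsilyloxy)but-3-ene | C=C[C@](C)(O[Si](CC)(CC)CC)COCc1ccc(OC)cc1 | intermediate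
20 | (S)-2-methyl-2-(triethylsilyloxy)but-3-en-1-ol | C=C[C@](C)(O[Si](CC)(CC)CC)CO | intermediate
21 | (S)-2-methyl-2-(triethylsilyloxy)but-3-enal | C=C[C@](C)(O[Si](CC)(CC)CC)C=O | intermediate
22 | (13S)-6α,17-diacetoxy-13-(triethylsilyloxy)-ent-labda-7,11E,14-triene | C=C[C@](C)(O[Si](CC)(CC)CC)/C=C/[C@@H]1C(COC(C)=O)=C[C@H](OC(C)=O)[C@@H]2C(C)(C)CCC[C@@]12C | intermediate
23 | (13S)-6α,17-diacetoxy-ent-labda-7,11E,14-trien-13-ol (CNP0103498.1) | C=C[C@](C)(O)/C=C/[C@@H]1C(COC(C)=O)=C[C@H](OC(C)=O)[C@@H]2C(C)(C)CCC[C@@]12C | target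

**Step count**

Total: 18 steps. Longest linear sequence: 13 steps (steps 1–11, 17, 18); the side branch is steps 12–16.

**Steps most likely to fail**

Step 8. The outer-sphere acetate must reach C6 on the α face, between the axial methyls on C4 and C10. This may be slow, so that delivery of metal-bound acetate on the β face or attack at C8 competes, with loss of facial or positional selectivity. The fallback sets C6 by hydride delivery and sets out from enone 10. Addition of (4-methoxybenzyloxy)methyllithium (from Bu3SnCH2OPMB and n-BuLi, THF, −78 °C) to the C8 carbonyl should give the tertiary allylic alcohol 8-hydroxy-17-(4-methoxybenzyloxy)-11-(tert-butyldiphenylsilyloxy)-ent-drim-6-ene F1. Oxidative 1,3-transposition with [C5H5NH][CrO3Cl] (pyridinium chlorochromate) in CH2Cl2 should give 17-(4-methoxybenzyloxy)-11-(tert-butyldiphenylsilyloxy)-ent-drim-7-en-6-one F2. DDQ in buffered CH2Cl2 frees the primary alcohol, 17-hydroxy-11-(tert-butyldiphenylsilyloxy)-ent-drim-7-en-6-one F3. NaBH4 with CeCl3·7H2O in MeOH should deliver hydride to the open β face of the C6 ketone and give the axial alcohol 11-(tert-butyldiphenylsilyloxy)-ent-drim-7-ene-6α,17-diol F4. Ac2O, DMAP and pyridine at 40 °C acetylate both hydroxyls, and the route is rejoined at 12.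

Step 17. The β-branched sulfonyl carbanion of 15 may add slowly to the α-quaternary aldehyde, and the C17 acetyl group could then be transferred to the C11 carbanion through a six-membered transition state. The fallback reverses the polarity and sets out from alcohol 13 (it also bypasses the hindered Mitsunobu of step 10). Dess–Martin oxidation gives 6α,17-diacetoxy-ent-drim-7-en-11-al F5, which is used cold and unpurified because its C9–H is allylic and α to the carbonyl. Alcohol 20 is converted with 1-phenyl-1H-tetrazole-5-thiol, PBu3 and 1,1'-(azodicarbonyl)dipiperidine in toluene at 60 °C into (S)-5-{[2-methyl-2-(triethylsilyloxy)but-3-en-1-yl]sulfanyl}-1-phenyl-1H-tetrazole F6. Oxidation with (NH4)6Mo7O24·4H2O and H2O2 gives (S)-5-{[2-methyl-2-(triethylsilyloxy)but-3-en-1-yl]sulfonyl}-1-phenyl-1H-tetrazole F7. F7 is metalated with LiN(SiMe3)2 in THF at −78 °C and F5 is added at once; the olefination rejoins the route at 22.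

Step 3. The two ketal diastereomers may not resolve on silica or by crystallisation. The fallback moves the resolving handle to an ester of the C11 alcohol and sets out from racemic 4. Ethylene glycol and TsOH give the racemic ketal ester, methyl 8,8-(ethylenedioxy) keto ester ketal F8. LiAlH4 gives the racemic ketal alcohol F9. Esterification with (S)-O-methylmandelic acid (EDC, DMAP, CH2Cl2, 0 °C) gives two diastereomeric esters, from which the ent-series (S)-O-methylmandelate F10 is isolated by chromatography or crystallisation. K2CO3 in MeOH returns the enantiopure ketal alcohol F11. 2 M HCl in THF removes the ketal, and the route is rejoined at 7.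

**Further compounds**

F1 | step 8 | 8-hydroxy-17-(4-methoxybenzyloxy)-11-(tert-butyldiphenylsilyloxy)-ent-drim-6-ene (8α-OH expected; C8 configuration is lost in the next step) | CC(C)(C)[Si](OC[C@@H]1[C@@](O)(COCc3ccc(OC)cc3)C=C[C@@H]2C(C)(C)CCC[C@@]12C)(c1ccccc1)c1ccccc1
F2 | step 8 | 17-(4-methoxybenzyloxy)-11-(tert-butyldiphenylsilyloxy)-ent-drim-7-en-6-one | CC(C)(C)[Si](OC[C@@H]1C(COCc3ccc(OC)cc3)=CC(=O)[C@@H]2C(C)(C)CCC[C@@]12C)(c1ccccc1)c1ccccc1
F3 | step 8 | 17-hydroxy-11-(tert-butyldiphenylsilyloxy)-ent-drim-7-en-6-one | CC(C)(C)[Si](OC[C@@H]1C(CO)=CC(=O)[C@@H]2C(C)(C)CCC[C@@]12C)(c1ccccc1)c1ccccc1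
F4 | step 8 | 11-(tert-butyldiphenylsilyloxy)-ent-drim-7-ene-6α,17-diol | CC(C)(C)[Si](OC[C@@H]1C(CO)=C[C@H](O)[C@@H]2C(C)(C)CCC[C@@]12C)(c1ccccc1)c1ccccc1
F5 | step 17 | 6α,17-diacetoxy-ent-drim-7-en-11-al | O=C[C@@H]1C(COC(C)=O)=C[C@H](OC(C)=O)[C@@H]2C(C)(C)CCC[C@@]12C
F6 | step 17 | (S)-5-{[2-methyl-2-(triethylsilyloxy)but-3-en-1-yl]sulfanyl}-1-phenyl-1H-tetrazole | C=C[C@](C)(O[Si](CC)(CC)CC)CSc1nnnn1-c1ccccc1
F7 | step 17 | (S)-5-{[2-methyl-2-(triethylsilyloxy)but-3-en-1-yl]sulfonyl}-1-phenyl-1H-tetrazole | C=C[C@](C)(O[Si](CC)(CC)CC)CS(=O)(=O)c1nnnn1-c1ccccc1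
F8 | step 3 | racemic ethylene ketal of keto ester 4 (SMILES shows the ent-series enantiomer) | COC(=O)[C@@H]1C3(OCCO3)CC[C@@H]2C(C)(C)CCC[C@@]12C
F9 | step 3 | racemic ethylene ketal of hydroxy ketone 7 (SMILES shows the ent-series enantiomer) | OC[C@@H]1C3(OCCO3)CC[C@@H]2C(C)(C)CCC[C@@]12C
F10 | step 3 | (S)-O-methylmandelate of the ent-series ethylene ketal alcohol | CO[C@H](C(=O)OC[C@@H]1C3(OCCO3)CC[C@@H]2C(C)(C)CCC[C@@]12C)c1ccccc1
F11 | step 3 | ethylene ketal of 7, single enantiomer | OC[C@@H]1C3(OCCO3)CC[C@@H]2C(C)(C)CCC[C@@]12C
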